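**Retrosynthetic overview**
- The target is 19-angeloyloxylabda-7,13(Z)-dien-15-oic acid. Its trans-decalin (rings A and B) with C5, C9, C10, the C12 carbon and a C8 oxygen (which becomes the 7-ene) is taken from (+)-sclareolide.
- Disconnections: the C19–O acyl bond (angeloylation), the C12–C13 bond (Negishi coupling of a C12 alkylzinc with a (Z)-3-iodobut-2-enoate made from but-2-ynoic acid), and the C19–O bond itself, formed by hydrogen transfer from C19 to a 6β-alkoxy radical.
- Feature on which the plan rests: the axial 4β-methyl carbon C19 on ring A and the 6β position on ring B are syn-axial across C5, and C6 is allylic to C7=C8. A 6β-oxygen can therefore be introduced by allylic oxidation, can reach C19, and can afterwards be removed by reductive cleavage of the allylic C6–O bond.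
- Ring order: rings A and B are kept from sclareolide and the lactone is opened in step 1. A temporary tetrahydrofuran (O–C19–C4–C5–C6) is closed in step 4 and opened in step 6; no other ring is formed.

Key step: step 4

Remark: labdane numbering is used throughout; C19 is the 4β (axial) carbon cis to C20, which is the configuration encoded in the target SMILES.

**Route**

Step 1
Reactants: 1 (+)-sclareolide
Product: 2 methyl 13,14,15,16-tetranorlabd-7-en-12-oate
Conditions: conc. H2SO4, MeOH, reflux, stopped when 1 is consumed; AgNO3–SiO2 chromatography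
Reagents that add atoms: methanol, CO
Why: Acid-mediated alkyl–oxygen cleavage of the tertiary lactone C8–O bond gives the C8 cation, Fischer esterification caps C12 and E1 loss of the axial 7α-hydrogen gives the trisubstituted 7-ene, while the 8(17)- and 8(9)-ene isomers that are expected alongside are removed on AgNO3-impregnated silica and C5, C9 and C10 are untouched.

Step 2
Reactants: 2 methyl 13,14,15,16-tetranorlabd-7-en-12-oate
Product: 3 methyl 6-oxo-13,14,15,16-tetranorlabd-7-en-12-oate
Conditions: CrO3, 3,5-dimethylpyrazole, CH2Cl2, −20 °C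
Reagents that add atoms: chromium trioxide, O=[Cr](=O)=O
Why: Allylic oxidation by the CrO3–3,5-dimethylpyrazole complex should attack the only allylic methylene (C6, next to the CH terminus of the trisubstituted alkene) and give the conjugated 7-en-6-one without touching the ester.

Step 3
Reactants: 3 methyl 6-oxo-13,14,15,16-tetranorlabd-7-en-12-oate
Product: 4 methyl 6β-hydroxy-13,14,15,16-tetranorlabd-7-en-12-oate
Conditions: NaBH4, CeCl3·7H2O, MeOH, −20 °C
Reagents that add atoms: none
Why: Luche 1,2-reduction in which hydride enters C6 from the α face, because the β face is closed by the syn-axial C19 and C20 methyl groups, which sets the axial 6β-alcohol and leaves the ester intact.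

Step 4
Reactants: 4 methyl 6β-hydroxy-13,14,15,16-tetranorlabd-7-en-12-oate
Product: 7 methyl 6β,19-epoxy-13,14,15,16-tetranorlabd-7-en-12-oate, via 6β-hypoiodite 5 (not isolated), via 19-iodo-6β-alcohol 6 (not isolated)
Conditions: PhI(OAc)2 (in portions), I2, cyclohexane, visible light (tungsten lamps), 25–40 °C
Reagents that add atoms: none
Why: Proposed new method: acetyl hypoiodite from PhI(OAc)2 and I2 O-iodinates the 6β-alcohol, visible light cleaves the O–I bond, the 6β-alkoxy radical takes a hydrogen from the 4β-methyl group C19 through a six-membered transition state, the C19 radical is iodinated, and the neopentyl iodide, activated by further oxidation at iodine, is displaced by the 6β-oxygen. The closest known reaction type is the hypoiodite etherification (Suárez conditions) of axial 6β-alcohols of steroids onto the syn-axial angular methyl group; new here are the allylic alcohol and the choice between two syn-axial methyl groups. The tetrahydrofuran O–C19–C4–C5–C6 closes in the 5-exo-tet mode. C4 becomes a stereocentre whose configuration is fixed by geometry, since only the axial 4β-methyl lies on the face of the 6β-oxygen and the equatorial 4α-methyl is out of reach. The step needs abstraction at C19 and not C20, and hydrogen transfer faster than β-scission of C5–C6, oxidation to enone 3 and iodine addition to C7=C8; in the half-chair of ring B the pseudo-axial C6–O bond leans away from C10 and towards C4 (ring torsion about C5–C6 near 45° instead of 55°), which should favour C19, and anti addition to the alkene is screened because it needs attack on the β face under C20. PhI(OAc)2 is added in portions in cyclohexane to keep electrophilic iodine low, and any enone 3 formed is returned to step 3.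

Step 5
Reactants: 7 methyl 6β,19-epoxy-13,14,15,16-tetranorlabd-7-en-12-oate
Product: 8 6β,19-epoxy-13,14,15,16-tetranorlabd-7-en-12-ol
Conditions: LiAlH4, THF, 0 °C
Reagents that add atoms: none
Why: Hydride reduction of the ester to the primary alcohol, to which the allylic ether and the alkene are inert.

Step 6
Reactants: 8 6β,19-epoxy-13,14,15,16-tetranorlabd-7-en-12-ol
Product: 9 13,14,15,16-tetranorlabd-7-ene-12,19-diol
Conditions: Li, NH3(l)/THF, −78 to −33 °C; then NH4Cl
Reagents that add atoms: none
Why: Dissolving-metal (Birch-type) cleavage of the allylic C6–O bond expels the C19 alkoxide and leaves the C6–C7–C8 allyl anion, which ammonia should protonate at its less substituted terminus C6 to return the trisubstituted 7-ene, with no new stereocentre and no reduction of the isolated alkene.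

Step 7
Reactants: 9 13,14,15,16-tetranorlabd-7-ene-12,19-diol
Product: 10 12-iodo-13,14,15,16-tetranorlabd-7-en-19-ol
Conditions: I2, PPh3, imidazole, CH2Cl2, 0 °C
Reagents that add atoms: iodine, II
Why: Appel-type iodination (alkoxyphosphonium ion, then SN2 by iodide) should be confined to the unhindered primary C12 alcohol, since the neopentyl C19 oxyphosphonium ion cannot be displaced and reverts to the alcohol on work-up.

Step 8
Reactants: 10 12-iodo-13,14,15,16-tetranorlabd-7-en-19-ol; 11 angelic acid
Product: 13 12-iodo-13,14,15,16-tetranorlabd-7-en-19-yl angelate, via angelic 2,4,6-trichlorobenzoic anhydride 12 (not isolated)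
Conditions: 11, 2,4,6-trichlorobenzoyl chloride, Et3N, toluene, rt; filter; then 10, toluene, 80 °C
Reagents that add atoms: none
Why: Yamaguchi-type acylation through the mixed anhydride without a nucleophilic catalyst transfers the (Z)-2-methylbut-2-enoyl group without isomerisation to the tiglate, and the ammonium salt is filtered off before heating so that the primary iodide meets neither chloride nor free amine.

Step 9
Reactants: 14 but-2-ynoic acid
Product: 15 (Z)-3-iodobut-2-enoic acid
Conditions: NaI, AcOH, 110 °C
Reagents that add atoms: sodium iodide, [Na+].[I-]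
Why: Conjugate hydroiodination of the ynoic acid, in which iodide adds to C3 and the allenoate is protonated anti, gives the (Z)-3-iodo acid.

Step 10
Reactants: 15 (Z)-3-iodobut-2-enoic acid
Product: 16 2-(trimethylsilyl)ethyl (Z)-3-iodobut-2-enoate
Conditions: Me3SiCH2CH2OH, PPh3, DIAD, THF, 0 °C to rt
Reagents that add atoms: 2-(trimethylsilyl)ethanol, C[Si](C)(C)CCO
Why: Mitsunobu esterification activates the alcohol and not the acid, so the (Z)-iodoenoate is never exposed to a nucleophilic acyl-transfer catalyst that could scramble its geometry.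

Step 11
Reactants: 13 12-iodo-13,14,15,16-tetranorlabd-7-en-19-yl angelate; 16 2-(trimethylsilyl)ethyl (Z)-3-iodobut-2-enoate
Product: 18 2-(trimethylsilyl)ethyl 19-angeloyloxylabda-7,13(Z)-dien-15-oate, via alkylzinc iodide 17 (not isolated)
Conditions: Zn dust (activated with BrCH2CH2Br, Me3SiCl), LiCl, THF, 40 °C; then 16, PdCl2(dppf) (5 mol%), THF, rt
Reagents that add atoms: none
Why: Zinc insertion into the primary C–I bond followed by Negishi coupling with the (Z)-alkenyl iodide proceeds with retention at the alkenyl carbon, so C12 ends cis to the carboxyl (13Z), and the alkylzinc tolerates both esters.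

Step 12
Reactants: 18 2-(trimethylsilyl)ethyl 19-angeloyloxylabda-7,13(Z)-dien-15-oate
Product: 19 19-angeloyloxylabda-7,13(Z)-dien-15-oic acid (CNP0249147.1)
Conditions: Bu4NF, THF, 0 °C to rt; dilute aq. HCl to pH 3
Reagents that add atoms: none
Why: Fluoride-induced fragmentation of the 2-(trimethylsilyl)ethyl ester (β-elimination of ethene) frees the acid under conditions that should leave the hindered angelate and both alkenes untouched.

**Compound list**
1 | (+)-sclareolide | CC1(C)CCC[C@]2(C)[C@H]3CC(=O)O[C@]3(C)CC[C@@H]12 | starting material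
2 | methyl 13,14,15,16-tetranorlabd-7-en-12-oate | CC1(C)CCC[C@]2(C)[C@@H](CC(=O)OC)C(C)=CC[C@@H]12 | intermediate
3 | methyl 6-oxo-13,14,15,16-tetranorlabd-7-en-12-oate | CC1(C)CCC[C@]2(C)[C@@H](CC(=O)OC)C(C)=CC(=O)[C@@H]12 | intermediate
4 | methyl 6β-hydroxy-13,14,15,16-tetranorlabd-7-en-12-oate | CC1(C)CCC[C@]2(C)[C@@H](CC(=O)OC)C(C)=C[C@@H](O)[C@@H]12 | intermediate
5 | methyl 6β-iodooxy-13,14,15,16-tetranorlabd-7-en-12-oate (hypoiodite of 4) | CC1(C)CCC[C@]2(C)[C@@H](CC(=O)OC)C(C)=C[C@@H](OI)[C@@H]12 | intermediate
6 | methyl 6β-hydroxy-19-iodo-13,14,15,16-tetranorlabd-7-en-12-oate | IC[C@@]1(C)CCC[C@]2(C)[C@@H](CC(=O)OC)C(C)=C[C@@H](O)[C@@H]12 | intermediate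
7 | methyl 6β,19-epoxy-13,14,15,16-tetranorlabd-7-en-12-oate | O1C[C@@]2(C)CCC[C@]3(C)[C@@H](CC(=O)OC)C(C)=C[C@@H]1[C@@H]23 | intermediate
8 | 6β,19-epoxy-13,14,15,16-tetranorlabd-7-en-12-ol | O1C[C@@]2(C)CCC[C@]3(C)[C@@H](CCO)C(C)=C[C@@H]1[C@@H]23 | intermediate
9 | 13,14,15,16-tetranorlabd-7-ene-12,19-diol | OC[C@@]1(C)CCC[C@]2(C)[C@@H](CCO)C(C)=CC[C@@H]12 | intermediate
10 | 12-iodo-13,14,15,16-tetranorlabd-7-en-19-ol | OC[C@@]1(C)CCC[C@]2(C)[C@@H](CCI)C(C)=CC[C@@H]12 | intermediate
11 | angelic acid, (Z)-2-methylbut-2-enoic acid | C/C=C(/C)C(=O)O | starting material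
12 | angelic 2,4,6-trichlorobenzoic anhydride | C/C=C(/C)C(=O)OC(=O)c1c(Cl)cc(Cl)cc1Cl | intermediate
13 | 12-iodo-13,14,15,16-tetranorlabd-7-en-19-yl angelate | C/C=C(/C)C(=O)OC[C@@]1(C)CCC[C@]2(C)[C@@H](CCI)C(C)=CC[C@@H]12 | intermediate
14 | but-2-ynoic acid | CC#CC(=O)O | starting material
15 | (Z)-3-iodobut-2-enoic acid | C/C(I)=C/C(=O)O | intermediate
16 | 2-(trimethylsilyl)ethyl (Z)-3-iodobut-2-enoate | C/C(I)=C/C(=O)OCC[Si](C)(C)C | intermediate
17 | (19-angeloyloxy-13,14,15,16-tetranorlabd-7-en-12-yl)zinc iodide | C/C=C(/C)C(=O)OC[C@@]1(C)CCC[C@]2(C)[C@@H](CC[Zn]I)C(C)=CC[C@@H]12 | intermediate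
18 | 2-(trimethylsilyl)ethyl 19-angeloyloxylabda-7,13(Z)-dien-15-oate | C/C=C(/C)C(=O)OC[C@@]1(C)CCC[C@]2(C)[C@@H](CC/C(C)=C\C(=O)OCC[Si](C)(C)C)C(C)=CC[C@@H]12 | intermediate
19 | 19-angeloyloxylabda-7,13(Z)-dien-15-oic acid (CNP0249147.1) | C/C=C(/C)C(=O)OC[C@@]1(C)CCC[C@]2(C)[C@@H](CC/C(C)=C\C(=O)O)C(C)=CC[C@@H]12 | target

**Step count**
Total: 12 steps. Longest linear sequence: 10 steps (steps 1–8, 11, 12); steps 9 and 10 make the coupling partner.

**Steps most likely to fail**

1. Step 4 (proposed new method). What may go wrong: electrophilic iodine may add across C7=C8 (iodoacetoxylation, or iodolactonisation through the C12 ester), or the allylic alcohol may be oxidised to the enone before the O–I bond is photolysed; hydrogen abstraction from C20 may also compete.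

2. Step 6. What may go wrong: the allyl anion may be protonated at C8 instead of C6, moving the alkene to C6=C7 and creating an uncontrolled C8 stereocentre; electron transfer to the unconjugated allylic ether may also be incomplete. Fallback, setting out from 7 (in place of steps 5 and 6) and returning at 9: the ether is opened under Lewis-acid conditions and the halide removed by a radical chain. Acetyl bromide with catalytic ZnCl2 in CH2Cl2 at 0 °C acylates the ring oxygen, and bromide opens the allylic C6–O bond with inversion to give methyl 19-acetoxy-6α-bromo-13,14,15,16-tetranorlabd-7-en-12-oate F1 (its C8 allylic isomer, if formed, leads to the same allyl radical). Bu3SnH with Et3B/air in toluene at 0 °C reduces the allylic bromide through the C6–C7–C8 allyl radical, which should take hydrogen at the less hindered C6 terminus, to give methyl 19-acetoxy-13,14,15,16-tetranorlabd-7-en-12-oate F2. LiAlH4 in THF then reduces both esters to diol 9.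

3. Step 8. What may go wrong: the angeloyl group may isomerise from Z to E during activation, or acylation of the neopentyl C19 alcohol may be so slow that the primary iodide is lost under forcing conditions. Fallback, setting out from 10 and returning at 13: the Z-alkene is built on the alcohol instead of being carried in. Alcohol 10 is esterified (DCC, cat. DMAP, CH2Cl2) with 2-[bis(2,2,2-trifluoroethoxy)phosphoryl]propanoic acid to give 12-iodo-13,14,15,16-tetranorlabd-7-en-19-yl 2-[bis(2,2,2-trifluoroethoxy)phosphoryl]propanoate F3 (mixture of epimers at the phosphonate α-carbon). Still–Gennari olefination (KHMDS, 18-crown-6, THF, −78 °C, acetaldehyde) should then deliver the (Z)-2-methylbut-2-enoate 13.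

**Further compounds**
F1 | step 6 | methyl 19-acetoxy-6α-bromo-13,14,15,16-tetranorlabd-7-en-12-oate | CC(=O)OC[C@@]1(C)CCC[C@]2(C)[C@@H](CC(=O)OC)C(C)=C[C@H](Br)[C@@H]12
F2 | step 6 | methyl 19-acetoxy-13,14,15,16-tetranorlabd-7-en-12-oate | CC(=O)OC[C@@]1(C)CCC[C@]2(C)[C@@H](CC(=O)OC)C(C)=CC[C@@H]12
F3 | step 8 | 12-iodo-13,14,15,16-tetranorlabd-7-en-19-yl 2-[bis(2,2,2-trifluoroethoxy)phosphoryl]propanoate | CC(C(=O)OC[C@@]1(C)CCC[C@]2(C)[C@@H](CCI)C(C)=CC[C@@H]12)P(=O)(OCC(F)(F)F)OCC(F)(F)F
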